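## Retrosynthetic overview

1. Target 18 ⇐ Pd(0) O-deallylation of 17 ⇐ SO3·pyridine on hydroquinone 16 ⇐ MOM removal from 15; the allyl group on O-4' keeps the OH ortho to CHO unsulfated.
2. 15 ⇐ O-allylation ⇐ magnesium-phenoxide ortho-formylation of vinylphenol 12, whose only free ortho carbon is C-3'.
3. 12 ⇐ E1 dehydration (C9=C11, E) ⇐ carbinol 11 ⇐ aryllithium (dianion of bromophenol 8) + aldehyde 3 (C11–C1' bond).
4. 8 ⇐ 2,5-dihydroxybenzaldehyde (MOM, Dakin, para-bromination); 3 ⇐ (−)-drimenol (α-face hydrogenation sets C8, then oxidation).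
5. Rings: none is built; the trans-decalin (C5, C10) comes with drimenol and the benzene ring with 2,5-dihydroxybenzaldehyde.

Assumption: (−)-drimenol is taken as a purchasable chiral-pool terpenoid, and the aryl sulfates are drawn as free acids although they are handled as sodium salts.

## Route

Step 1
Reactants: 1 (−)-drimenol
Product: 2 [(1S,2S,4aS,8aS)-2,5,5,8a-tetramethyldecahydronaphthalen-1-yl]methanol
Conditions: H2 (4 atm), PtO2 (10 mol %), EtOAc, rt
Reagents that add atoms: none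
Why: Heterogeneous catalytic hydrogenation in which the Δ7 alkene is adsorbed on its α-face, opposite the axial C10 methyl and the C9 CH2OH, so H is delivered from below and C8 becomes S (8β-methyl, axial).

Step 2
Reactants: 2 [(1S,2S,4aS,8aS)-2,5,5,8a-tetramethyldecahydronaphthalen-1-yl]methanol
Product: 3 (1S,2S,4aS,8aS)-2,5,5,8a-tetramethyldecahydronaphthalene-1-carbaldehyde
Conditions: Dess–Martin periodinane, CH2Cl2, 0 °C to rt
Reagents that add atoms: none
Why: Dess–Martin oxidation stops at the aldehyde; C8 is β to the carbonyl and cannot epimerise, and the α-centre C9 is erased later.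

Step 3
Reactants: 4 2,5-dihydroxybenzaldehyde
Product: 5 2,5-bis(methoxymethoxy)benzaldehyde
Conditions: MOMCl (3 equiv), i-Pr2NEt, CH2Cl2, 0 °C to reflux
Reagents that add atoms: chloromethyl methyl ether (MOMCl), COCCl
Why: O-alkylation of both phenols (Williamson-type acetal formation) gives MOM ethers that survive organolithiums and chelate lithium.

Step 4
Reactants: 5 2,5-bis(methoxymethoxy)benzaldehyde
Product: 7 2,5-bis(methoxymethoxy)phenol, via 2,5-bis(methoxymethoxy)phenyl formate 6 (not isolated)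
Conditions: mCPBA, CH2Cl2, 0 °C to rt; then K2CO3 (cat.), MeOH, rt
Reagents that add atoms: 3-chloroperoxybenzoic acid (mCPBA), OOC(=O)c1cccc(Cl)c1
Why: Dakin-type Baeyer–Villiger oxidation in which the electron-rich aryl group migrates to give the aryl formate, which mild methanolysis cleaves to the phenol.

Step 5
Reactants: 7 2,5-bis(methoxymethoxy)phenol
Product: 8 4-bromo-2,5-bis(methoxymethoxy)phenol
Conditions: NBS (1.0 equiv), MeCN, −20 to 0 °C
Reagents that add atoms: N-bromosuccinimide (NBS), O=C1CCC(=O)N1Br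
Why: Electrophilic aromatic bromination goes para to the free OH (and ortho to an OMOM), the other activated site being crowded between two oxygens.

Step 6
Reactants: 8 4-bromo-2,5-bis(methoxymethoxy)phenol; 3 (1S,2S,4aS,8aS)-2,5,5,8a-tetramethyldecahydronaphthalene-1-carbaldehyde
Product: 11 4-{hydroxy[(1S,2S,4aS,8aS)-2,5,5,8a-tetramethyldecahydronaphthalen-1-yl]methyl}-2,5-bis(methoxymethoxy)phenol (both carbinol epimers), via lithium 4-bromo-2,5-bis(methoxymethoxy)phenoxide 9 (not isolated), via lithium 4-lithio-2,5-bis(methoxymethoxy)phenoxide 10 (not isolated)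
Conditions: 8, t-BuLi (3.1 equiv), THF, −78 °C; then 3 (0.8 equiv), −78 to −20 °C; aq. NH4Cl
Reagents that add atoms: none
Why: Phenol deprotonation followed by Br–Li exchange gives an OMOM-chelated aryllithium that adds 1,2 to the aldehyde; the new carbinol centre forms as an epimer mixture that step 7 erases.

Step 7
Reactants: 11 4-{hydroxy[(1S,2S,4aS,8aS)-2,5,5,8a-tetramethyldecahydronaphthalen-1-yl]methyl}-2,5-bis(methoxymethoxy)phenol
Product: 12 2,5-bis(methoxymethoxy)-4-{(E)-[(2S,4aS,8aS)-2,5,5,8a-tetramethyloctahydronaphthalen-1(2H)-ylidene]methyl}phenol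
Conditions: PPTS (10 mol %), toluene, 60 °C
Reagents that add atoms: none
Why: Acid-catalysed E1 dehydration through the para-hydroxy/ortho-alkoxy-stabilised benzylic cation; loss of H-9 gives the conjugated alkene as the thermodynamic E isomer (aryl syn to C8–H, away from quaternary C10) without touching C8.

Step 8
Reactants: 12 2,5-bis(methoxymethoxy)-4-{(E)-[(2S,4aS,8aS)-2,5,5,8a-tetramethyloctahydronaphthalen-1(2H)-ylidene]methyl}phenol
Product: 14 2-hydroxy-3,6-bis(methoxymethoxy)-5-{(E)-[(2S,4aS,8aS)-2,5,5,8a-tetramethyloctahydronaphthalen-1(2H)-ylidene]methyl}benzaldehyde, via ortho-hydroxymethyl phenol 13 (not isolated)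
Conditions: MgCl2 (3 equiv), Et3N (6 equiv), (CH2O)n (8 equiv), THF, reflux; 5% citric acid work-up
Reagents that add atoms: paraformaldehyde (formaldehyde), C=O
Why: Casnati–Skattebøl ortho-formylation, in which the magnesium phenoxide delivers formaldehyde to the only free ortho carbon and a second formaldehyde oxidises the benzylic alkoxide by hydride transfer.

Step 9
Reactants: 14 2-hydroxy-3,6-bis(methoxymethoxy)-5-{(E)-[(2S,4aS,8aS)-2,5,5,8a-tetramethyloctahydronaphthalen-1(2H)-ylidene]methyl}benzaldehyde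
Product: 15 2-(allyloxy)-3,6-bis(methoxymethoxy)-5-{(E)-[(2S,4aS,8aS)-2,5,5,8a-tetramethyloctahydronaphthalen-1(2H)-ylidene]methyl}benzaldehyde
Conditions: allyl bromide, K2CO3, DMF, 40 °C
Reagents that add atoms: allyl bromide, C=CCBr
Why: Williamson etherification of the only free phenol marks O-4' with a group that resists acid and sulfation but is removed by Pd(0).

Step 10
Reactants: 15 2-(allyloxy)-3,6-bis(methoxymethoxy)-5-{(E)-[(2S,4aS,8aS)-2,5,5,8a-tetramethyloctahydronaphthalen-1(2H)-ylidene]methyl}benzaldehyde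
Product: 16 2-(allyloxy)-3,6-dihydroxy-5-{(E)-[(2S,4aS,8aS)-2,5,5,8a-tetramethyloctahydronaphthalen-1(2H)-ylidene]methyl}benzaldehyde
Conditions: 3 M aq. HCl–THF (1:4), rt to 40 °C, argon
Reagents that add atoms: none
Why: Acid hydrolysis of the two aryl MOM acetals; dilute aqueous acid in a basic ether solvent is too weak to protonate the hindered styrene toward spirocyclisation, and the allyl ether and aldehyde are inert.

Step 11
Reactants: 16 2-(allyloxy)-3,6-dihydroxy-5-{(E)-[(2S,4aS,8aS)-2,5,5,8a-tetramethyloctahydronaphthalen-1(2H)-ylidene]methyl}benzaldehyde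
Product: 17 2-(allyloxy)-3,6-bis(sulfooxy)-5-{(E)-[(2S,4aS,8aS)-2,5,5,8a-tetramethyloctahydronaphthalen-1(2H)-ylidene]methyl}benzaldehyde
Conditions: SO3·pyridine (8 equiv), pyridine, 50 °C, argon; aq. NaHCO3, C18 chromatography
Reagents that add atoms: sulfur trioxide–pyridine complex, O=S(=O)=O.c1ccncc1
Why: O-sulfation of both free phenols with the SO3–amine complex; O-4' is blocked as its allyl ether, so only the 2',5'-bis(sulfate) can form.

Step 12
Reactants: 17 2-(allyloxy)-3,6-bis(sulfooxy)-5-{(E)-[(2S,4aS,8aS)-2,5,5,8a-tetramethyloctahydronaphthalen-1(2H)-ylidene]methyl}benzaldehyde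
Product: 18 2-hydroxy-3,6-bis(sulfooxy)-5-{(E)-[(2S,4aS,8aS)-2,5,5,8a-tetramethyloctahydronaphthalen-1(2H)-ylidene]methyl}benzaldehyde
Conditions: Pd(PPh3)4 (5 mol %), morpholine, THF–MeOH, rt; H+ ion-exchange resin, 0 °C
Reagents that add atoms: none
Why: Tsuji–Trost deallylation in which Pd(0) ionises the aryl allyl ether (ortho-formyl phenoxide leaving group) and morpholine traps the π-allyl; sulfate monoesters, the aldehyde and the trisubstituted alkene are untouched.

## Compound list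

1 | (−)-drimenol, [(1S,4aS,8aS)-2,5,5,8a-tetramethyl-1,4,4a,5,6,7,8,8a-octahydronaphthalen-1-yl]methanol | CC1=CC[C@H]2C(C)(C)CCC[C@]2(C)[C@H]1CO | starting material
2 | [(1S,2S,4aS,8aS)-2,5,5,8a-tetramethyldecahydronaphthalen-1-yl]methanol (8β-methyl, cis to the C10 methyl and the CH2OH; trans-decalin) | C[C@H]1CC[C@H]2C(C)(C)CCC[C@]2(C)[C@H]1CO | intermediate
3 | (1S,2S,4aS,8aS)-2,5,5,8a-tetramethyldecahydronaphthalene-1-carbaldehyde | C[C@H]1CC[C@H]2C(C)(C)CCC[C@]2(C)[C@H]1C=O | intermediate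
4 | 2,5-dihydroxybenzaldehyde | O=Cc1cc(O)ccc1O | starting material
5 | 2,5-bis(methoxymethoxy)benzaldehyde | O=Cc1cc(OCOC)ccc1OCOC | intermediate
6 | 2,5-bis(methoxymethoxy)phenyl formate | O=COc1cc(OCOC)ccc1OCOC | intermediate
7 | 2,5-bis(methoxymethoxy)phenol | Oc1cc(OCOC)ccc1OCOC | intermediate
8 | 4-bromo-2,5-bis(methoxymethoxy)phenol | Oc1cc(OCOC)c(Br)cc1OCOC | intermediate
9 | lithium 4-bromo-2,5-bis(methoxymethoxy)phenoxide | [Li]Oc1cc(OCOC)c(Br)cc1OCOC | intermediate
10 | lithium 4-lithio-2,5-bis(methoxymethoxy)phenoxide | [Li]Oc1cc(OCOC)c([Li])cc1OCOC | intermediate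
11 | 4-{hydroxy[(1S,2S,4aS,8aS)-2,5,5,8a-tetramethyldecahydronaphthalen-1-yl]methyl}-2,5-bis(methoxymethoxy)phenol (carbinol centre: both epimers) | C[C@H]1CC[C@H]2C(C)(C)CCC[C@]2(C)[C@H]1C(O)c1cc(OCOC)c(O)cc1OCOC | intermediate
12 | 2,5-bis(methoxymethoxy)-4-{(E)-[(2S,4aS,8aS)-2,5,5,8a-tetramethyloctahydronaphthalen-1(2H)-ylidene]methyl}phenol | C[C@H]1CC[C@H]2C(C)(C)CCC[C@]2(C)/C1=C/c1cc(OCOC)c(O)cc1OCOC | intermediate
13 | 2-(hydroxymethyl)-3,6-bis(methoxymethoxy)-4-{(E)-[(2S,4aS,8aS)-2,5,5,8a-tetramethyloctahydronaphthalen-1(2H)-ylidene]methyl}phenol | C[C@H]1CC[C@H]2C(C)(C)CCC[C@]2(C)/C1=C/c1cc(OCOC)c(O)c(CO)c1OCOC | intermediate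
14 | 2-hydroxy-3,6-bis(methoxymethoxy)-5-{(E)-[(2S,4aS,8aS)-2,5,5,8a-tetramethyloctahydronaphthalen-1(2H)-ylidene]methyl}benzaldehyde | C[C@H]1CC[C@H]2C(C)(C)CCC[C@]2(C)/C1=C/c1cc(OCOC)c(O)c(C=O)c1OCOC | intermediate
15 | 2-(allyloxy)-3,6-bis(methoxymethoxy)-5-{(E)-[(2S,4aS,8aS)-2,5,5,8a-tetramethyloctahydronaphthalen-1(2H)-ylidene]methyl}benzaldehyde | C[C@H]1CC[C@H]2C(C)(C)CCC[C@]2(C)/C1=C/c1cc(OCOC)c(OCC=C)c(C=O)c1OCOC | intermediate
16 | 2-(allyloxy)-3,6-dihydroxy-5-{(E)-[(2S,4aS,8aS)-2,5,5,8a-tetramethyloctahydronaphthalen-1(2H)-ylidene]methyl}benzaldehyde | C[C@H]1CC[C@H]2C(C)(C)CCC[C@]2(C)/C1=C/c1cc(O)c(OCC=C)c(C=O)c1O | intermediate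
17 | 2-(allyloxy)-3,6-bis(sulfooxy)-5-{(E)-[(2S,4aS,8aS)-2,5,5,8a-tetramethyloctahydronaphthalen-1(2H)-ylidene]methyl}benzaldehyde | C[C@H]1CC[C@H]2C(C)(C)CCC[C@]2(C)/C1=C/c1cc(OS(=O)(=O)O)c(OCC=C)c(C=O)c1OS(=O)(=O)O | intermediate
18 | 2-hydroxy-3,6-bis(sulfooxy)-5-{(E)-[(2S,4aS,8aS)-2,5,5,8a-tetramethyloctahydronaphthalen-1(2H)-ylidene]methyl}benzaldehyde (CNP0309628.1) | C[C@H]1CC[C@H]2C(C)(C)CCC[C@]2(C)/C1=C/c1cc(OS(=O)(=O)O)c(O)c(C=O)c1OS(=O)(=O)O | target

## Step count and risks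

Total step count: 12. Longest linear sequence: 10 steps (steps 3–12, from 2,5-dihydroxybenzaldehyde); the terpenoid branch joins after 2 steps.

The three steps most likely to fail:

Step 6 (dianion coupling). The dilithio species 10 may be poorly soluble, or may act as a base toward the hindered, enolisable aldehyde 3. The fallback sets out from 8 and comes back at 11. The phenol of 8 is silylated (TIPSCl, imidazole, DMF) to the TIPS ether F1. n-BuLi (THF, −78 °C) converts it into the mono-aryllithium F2, which is added to 3 to give the silylated carbinol F3. TBAF (THF, 0 °C) then frees the phenol and gives 11.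

Step 8 (ortho-formylation). The only free ortho carbon lies between the OH and an OMOM group, so formaldehyde delivery may be slow on this electron-rich vinylphenol. The fallback sets out from 12 and comes back at 15, bypassing 14. Amine-catalysed ortho-bromination (NBS, cat. i-Pr2NH, CH2Cl2, −78 °C) gives the bromophenol F4. O-allylation (allyl bromide, K2CO3, DMF) gives the bromo allyl ether F5. Br–Li exchange (t-BuLi, 2 equiv, THF, −78 °C) gives the aryllithium F6. DMF converts this into the lithium hemiaminal alkoxide F7, which collapses to 15 on aqueous work-up.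

Step 11 (bis-sulfation). The 2'-OH is hydrogen-bonded to the aldehyde and flanked by the alkenyl group, hydroquinone 16 is air-sensitive, and a mono-/bis-sulfate salt mixture would be hard to separate. The fallback sets out from 16 and comes back at 17. Both phenols are sulfated as protected diesters with 2,2,2-trichloroethyl chlorosulfate (Et3N, DMAP, THF, 0 °C) to give the bis(trichloroethyl sulfate) F8, a neutral compound that can be purified on silica. Zn dust and HCO2NH4 in MeOH then remove both trichloroethyl groups by reductive fragmentation and give 17.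

## Further compounds

F1 | step 6 | (4-bromo-2,5-bis(methoxymethoxy)phenoxy)tri(propan-2-yl)silane | CC(C)[Si](Oc1cc(OCOC)c(Br)cc1OCOC)(C(C)C)C(C)C
F2 | step 6 | [2,5-bis(methoxymethoxy)-4-(triisopropylsilyloxy)phenyl]lithium | CC(C)[Si](Oc1cc(OCOC)c([Li])cc1OCOC)(C(C)C)C(C)C
F3 | step 6 | [2,5-bis(methoxymethoxy)-4-(triisopropylsilyloxy)phenyl][(1S,2S,4aS,8aS)-2,5,5,8a-tetramethyldecahydronaphthalen-1-yl]methanol (both carbinol epimers) | C[C@H]1CC[C@H]2C(C)(C)CCC[C@]2(C)[C@H]1C(O)c1cc(OCOC)c(O[Si](C(C)C)(C(C)C)C(C)C)cc1OCOC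
F4 | step 8 | 2-bromo-3,6-bis(methoxymethoxy)-4-{(E)-[(2S,4aS,8aS)-2,5,5,8a-tetramethyloctahydronaphthalen-1(2H)-ylidene]methyl}phenol | C[C@H]1CC[C@H]2C(C)(C)CCC[C@]2(C)/C1=C/c1cc(OCOC)c(O)c(Br)c1OCOC
F5 | step 8 | 2-(allyloxy)-3-bromo-1,4-bis(methoxymethoxy)-5-{(E)-[(2S,4aS,8aS)-2,5,5,8a-tetramethyloctahydronaphthalen-1(2H)-ylidene]methyl}benzene | C[C@H]1CC[C@H]2C(C)(C)CCC[C@]2(C)/C1=C/c1cc(OCOC)c(OCC=C)c(Br)c1OCOC
F6 | step 8 | [2-(allyloxy)-3,6-bis(methoxymethoxy)-5-{(E)-[(2S,4aS,8aS)-2,5,5,8a-tetramethyloctahydronaphthalen-1(2H)-ylidene]methyl}phenyl]lithium | C[C@H]1CC[C@H]2C(C)(C)CCC[C@]2(C)/C1=C/c1cc(OCOC)c(OCC=C)c([Li])c1OCOC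
F7 | step 8 | lithium (dimethylamino)[2-(allyloxy)-3,6-bis(methoxymethoxy)-5-{(E)-[(2S,4aS,8aS)-2,5,5,8a-tetramethyloctahydronaphthalen-1(2H)-ylidene]methyl}phenyl]methanolate | C[C@H]1CC[C@H]2C(C)(C)CCC[C@]2(C)/C1=C/c1cc(OCOC)c(OCC=C)c(C(O[Li])N(C)C)c1OCOC
F8 | step 11 | 2-(allyloxy)-3,6-bis{[(2,2,2-trichloroethoxy)sulfonyl]oxy}-5-{(E)-[(2S,4aS,8aS)-2,5,5,8a-tetramethyloctahydronaphthalen-1(2H)-ylidene]methyl}benzaldehyde | C[C@H]1CC[C@H]2C(C)(C)CCC[C@]2(C)/C1=C/c1cc(OS(=O)(=O)OCC(Cl)(Cl)Cl)c(OCC=C)c(C=O)c1OS(=O)(=O)OCC(Cl)(Cl)Cl
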